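The 1,2-dioxane (ring atoms O1, O2, C3, C4, C5, C6) is taken apart at O2–C3 and O1–C6. C6 carries O1 and the acetic acid arm (C7, C8), so it is a β-peroxy acid and maps onto a 4-substituted β-lactone opened at its alkyl carbon, whereas C3 is at the ketone oxidation level and can accept the second peroxide oxygen. One operation with hydrogen peroxide on a keto β-lactone should therefore bring in the O–O unit, close the ring, set C6 by inversion and uncover the acid. The precursor is an acyclic (4R)-β-lactone with a ketone two methylenes away that already bears the complete dienyne chain; exchange of hydroxyl for methoxyl at C3 completes the target.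

Key step: step 8

Assumption: O-trimethylsilylquinidine is taken as the pseudoenantiomer that gives the 4R lactone from an unbranched aldehyde; if the sense proves opposite, O-trimethylsilylquinine replaces it and nothing else changes.

Step 1
Reactants: 1 dec-9-en-1-ol
Product: 2 dec-9-enal
Conditions: TEMPO (10 mol%), PhI(OAc)2 (1.1 equiv), CH2Cl2, rt
Reagents that add atoms: none
Why: Oxoammonium-mediated (TEMPO) oxidation of a primary alcohol stops at the aldehyde and does not touch the terminal alkene.

Step 2
Reactants: 2 dec-9-enal
Product: 3 (1E)-1-iodoundeca-1,10-diene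
Conditions: CrCl2 (6 equiv), CHI3 (2 equiv), 1,4-dioxane/THF (6:1), 0 °C to rt
Reagents that add atoms: iodoform, IC(I)I
Why: Takai olefination, in which the geminal dichromium species formed from CHI3 and divalent chromium adds to the aldehyde and eliminates to the E-vinyl iodide (the dioxane co-solvent raises the E preference), while the isolated terminal alkene is inert and any minor Z isomer is removed by chromatography here or after step 4.

Step 3
Reactants: 4 hex-5-ynoic acid
Product: 6 N-methoxy-N-methylhex-5-ynamide, via acyl imidazole 5 (not isolated)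
Conditions: CDI (1.1 equiv), CH2Cl2, rt; then MeNH(OMe)·HCl (1.2 equiv), rt
Reagents that add atoms: N,O-dimethylhydroxylamine hydrochloride, Cl.CNOC
Why: Weinreb amide formation by acyl-imidazole activation and aminolysis, for which the terminal alkyne needs no protection.

Step 4
Reactants: 3 (1E)-1-iodoundeca-1,10-diene; 6 N-methoxy-N-methylhex-5-ynamide
Product: 7 (7E)-N-methoxy-N-methylheptadeca-7,16-dien-5-ynamide
Conditions: Pd(PPh3)2Cl2 (3 mol%), CuI (6 mol%), Et3N, THF, rt, degassed
Reagents that add atoms: none
Why: Sonogashira coupling, in which oxidative addition of the vinyl iodide to zerovalent palladium, transmetalation from the copper acetylide and reductive elimination proceed with retention of the E geometry and leave the Weinreb amide untouched.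

Step 5
Reactants: 7 (7E)-N-methoxy-N-methylheptadeca-7,16-dien-5-ynamide; 8 2-(2-bromoethyl)-1,3-dioxolane
Product: 10 (9E)-1-(1,3-dioxolan-2-yl)nonadeca-9,18-dien-7-yn-3-one, via Grignard reagent 9 (not isolated)
Conditions: 8, Mg, THF, 20–25 °C; then 7, THF, 0 °C; aq. NH4Cl
Reagents that add atoms: none
Why: Weinreb ketone synthesis, in which the Grignard reagent adds only once because the magnesium-chelated tetrahedral adduct survives until the quench, and neither the enyne nor the terminal alkene reacts.

Step 6
Reactants: 10 (9E)-1-(1,3-dioxolan-2-yl)nonadeca-9,18-dien-7-yn-3-one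
Product: 11 (10E)-4-oxoicosa-10,19-dien-8-ynal
Conditions: 2 M HCl, THF, rt; used crude at once
Reagents that add atoms: water, O
Why: Acid-catalysed acetal hydrolysis frees the aldehyde under conditions expected to be too mild for aldol or furan-forming condensation of the 1,4-dicarbonyl unit.

Step 7
Reactants: 11 (10E)-4-oxoicosa-10,19-dien-8-ynal; 12 acetyl chloride
Product: 14 (4R)-4-[(9E)-3-oxononadeca-9,18-dien-7-yn-1-yl]oxetan-2-one, via ketene 13 (not isolated)
Conditions: AcCl (slow addition), iPr2NEt, O-trimethylsilylquinidine (10 mol%), LiClO4, CH2Cl2/Et2O, −78 °C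
Reagents that add atoms: none
Why: Nucleophile-catalysed asymmetric ketene–aldehyde [2+2] cycloaddition, in which ketene 13, released from acetyl chloride by the amine base, forms a chiral ammonium enolate with the alkaloid that adds to one face of the LiClO4-activated aldehyde and lactonises, so that the catalyst sets C4 as R while the less electrophilic ketone should remain a spectator at −78 °C.

Step 8
Reactants: 14 (4R)-4-[(9E)-3-oxononadeca-9,18-dien-7-yn-1-yl]oxetan-2-one; 15 hydrogen peroxide
Product: 17 2-[(3R,6S)-3-[(6E)-hexadeca-6,15-dien-4-yn-1-yl]-3-hydroxy-1,2-dioxan-6-yl]acetic acid, via hydroperoxy hemiketal 16 (not isolated)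
Conditions: H2O2 (anhydrous ethereal solution, 10 equiv), Et2O, 0 °C, 1 h; then Yb(OTf)3 (10 mol%), 0 °C to rt
Reagents that add atoms: none
Why: Proposed new method: excess H2O2 adds reversibly to the C3 ketone (ketone perhydrolysis) to give hydroperoxy hemiketal 16, and once Yb(OTf)3 binds the lactone carbonyl the terminal peroxide oxygen attacks C6 from the back as the carboxylate leaves, so that the O1–C6 bond follows the O2–C3 bond and C8 appears as the free acid; the closest known reaction types are Lewis-acid opening of oxetanes and epoxides by hydrogen peroxide or tethered hydroperoxides and the invertive alkyl–oxygen opening of keto β-lactones by the ketone oxygen. The 1,2-dioxane closes in a 6-exo-tet mode, and release of the four-ring strain should make the closure irreversible. C6 is substrate-controlled: the stereospecific SN2 displacement inverts the 4R lactone carbon to 6S. C3 is under thermodynamic control, because the peroxyhemiketal epimerises by ring–chain tautomerism to the chair with axial hydroxyl (anomeric effect) and both carbon substituents equatorial, which is 3R. The step needs attack at the alkyl carbon C6 and not at the acyl carbon C8, and by the peroxide oxygen and not by the ketone or hemiketal oxygen (five-membered closure); Lewis-acid coordination of the carbonyl oxygen favours alkyl–oxygen cleavage, and loading the ketone with H2O2 before the Lewis acid is added, together with the higher nucleophilicity of the hydroperoxide oxygen, should favour the six-membered closure. Should H2O2 open the lactone at C6 intermolecularly first, the resulting β-hydroperoxy acid would close onto the ketone to the same product.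

Step 9
Reactants: 17 2-[(3R,6S)-3-[(6E)-hexadeca-6,15-dien-4-yn-1-yl]-3-hydroxy-1,2-dioxan-6-yl]acetic acid
Product: 18 2-[(3R,6S)-3-[(6E)-hexadeca-6,15-dien-4-yn-1-yl]-3-methoxy-1,2-dioxan-6-yl]acetic acid
Conditions: MeOH, p-TsOH·H2O (5 mol%), 0 °C to rt, short reaction time; pH 4 buffer work-up
Reagents that add atoms: methanol, CO
Why: Acid-catalysed peroxyhemiketal-to-peroxyketal exchange through the cyclic peroxycarbenium ion, in which methanol adds axially and the equilibrium likewise favours axial methoxyl (anomeric effect) with the chain equatorial, giving 3R, while C6 is untouched and Fischer esterification of the acid is expected to be slower than the exchange.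

Compound list
1 | dec-9-en-1-ol | C=CCCCCCCCCO | starting material
2 | dec-9-enal | C=CCCCCCCCC=O | intermediate
3 | (1E)-1-iodoundeca-1,10-diene | C=CCCCCCCC/C=C/I | intermediate
4 | hex-5-ynoic acid | C#CCCCC(=O)O | starting material
5 | 1-(1H-imidazol-1-yl)hex-5-yn-1-one | C#CCCCC(=O)n1ccnc1 | intermediate (not isolated)
6 | N-methoxy-N-methylhex-5-ynamide | C#CCCCC(=O)N(C)OC | intermediate
7 | (7E)-N-methoxy-N-methylheptadeca-7,16-dien-5-ynamide | C=CCCCCCCC/C=C/C#CCCCC(=O)N(C)OC | intermediate
8 | 2-(2-bromoethyl)-1,3-dioxolane | BrCCC1OCCO1 | starting material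
9 | [2-(1,3-dioxolan-2-yl)ethyl]magnesium bromide | Br[Mg]CCC1OCCO1 | intermediate (not isolated)
10 | (9E)-1-(1,3-dioxolan-2-yl)nonadeca-9,18-dien-7-yn-3-one | C=CCCCCCCC/C=C/C#CCCCC(=O)CCC1OCCO1 | intermediate
11 | (10E)-4-oxoicosa-10,19-dien-8-ynal | C=CCCCCCCC/C=C/C#CCCCC(=O)CCC=O | intermediate
12 | acetyl chloride | CC(=O)Cl | starting material
13 | ketene (ethenone) | C=C=O | intermediate (not isolated)
14 | (4R)-4-[(9E)-3-oxononadeca-9,18-dien-7-yn-1-yl]oxetan-2-one | C=CCCCCCCC/C=C/C#CCCCC(=O)CC[C@@H]1CC(=O)O1 | intermediate
15 | hydrogen peroxide | OO | starting material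
16 | (4R)-4-[(9E)-3-hydroperoxy-3-hydroxynonadeca-9,18-dien-7-yn-1-yl]oxetan-2-one (both C3 epimers) | C=CCCCCCCC/C=C/C#CCCCC(O)(OO)CC[C@@H]1CC(=O)O1 | intermediate (not isolated)
17 | 2-[(3R,6S)-3-[(6E)-hexadeca-6,15-dien-4-yn-1-yl]-3-hydroxy-1,2-dioxan-6-yl]acetic acid | C=CCCCCCCC/C=C/C#CCCC[C@]1(O)CC[C@@H](CC(=O)O)OO1 | intermediate
18 | 2-[(3R,6S)-3-[(6E)-hexadeca-6,15-dien-4-yn-1-yl]-3-methoxy-1,2-dioxan-6-yl]acetic acid | C=CCCCCCCC/C=C/C#CCCC[C@]1(OC)CC[C@@H](CC(=O)O)OO1 | target

Total step count: 9
Longest linear sequence: 8 steps (1 → 2 → 3 → 7 → 10 → 11 → 14 → 17 → 18)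

Steps most likely to fail

Step 8 (the proposed new method). What may go wrong:
- attack of peroxide at the acyl carbon, giving a β-hydroxy peracid that could also epoxidise the alkenes;
- five-membered closure by the ketone or hemiketal oxygen onto C6;
- ionisation at C6 with loss of configuration.

Ethereal H2O2 is kept dilute and cold and is handled behind a shield. The fallback uses known chemistry, sets out from 11 and comes back at 18. Keto aldehyde 11 is olefinated with ethyl (triphenylphosphoranylidene)acetate (Wittig reaction, CH2Cl2, rt) to ethyl (2E,12E)-6-oxodocosa-2,12,21-trien-10-ynoate F1. Urea–hydrogen peroxide with Sc(OTf)3 in methanol converts the ketone into ethyl (2E,12E)-6-hydroperoxy-6-methoxydocosa-2,12,21-trien-10-ynoate F2. Et2NH in CF3CH2OH then closes the ring by intramolecular oxa-Michael addition of the hydroperoxide to the enoate, giving ethyl 2-[3-[(6E)-hexadeca-6,15-dien-4-yn-1-yl]-3-methoxy-1,2-dioxan-6-yl]acetate F3 as a mixture of stereoisomers. Acid in methanol equilibrates C3 to the axial-methoxyl (3,6-cis) racemate, which is resolved by preparative chromatography on a chiral stationary phase to ethyl 2-[(3R,6S)-3-[(6E)-hexadeca-6,15-dien-4-yn-1-yl]-3-methoxy-1,2-dioxan-6-yl]acetate F4. LiOH in THF/H2O at 0 °C then gives 18. This path gives up control of C6 and pays for it with a resolution.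

Step 7. What may go wrong:
- low enantioselectivity or conversion with the keto aldehyde;
- aldol self-condensation of the 1,4-dicarbonyl under amine and lithium salt;
- ketene dimerisation outrunning the cycloaddition.

The fallback sets out from 11 and comes back at 14. The titanium enolate of 1-[(4R)-4-(propan-2-yl)-2-sulfanylidene-1,3-thiazolidin-3-yl]ethan-1-one (TiCl4, iPr2NEt, CH2Cl2, −78 °C) adds to aldehyde 11 in an auxiliary-controlled acetate aldol reaction. The 4R auxiliary is expected to give the 3R carbinol, (3R,12E)-3-hydroxy-1-[(4R)-4-(propan-2-yl)-2-sulfanylidene-1,3-thiazolidin-3-yl]docosa-12,21-dien-10-yne-1,6-dione F5, and the minor diastereomer is removed by chromatography. LiOH in THF/H2O at 0 °C releases the auxiliary and gives (3R,12E)-3-hydroxy-6-oxodocosa-12,21-dien-10-ynoic acid F6. PhSO2Cl in pyridine at 0 °C closes the β-lactone by carboxyl activation, with retention at the carbinol carbon, to give 14.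

Step 9. What may go wrong:
- Fischer esterification of the acid running alongside the ketal exchange;
- incomplete anomer control at C3;
- acid-induced degradation of the peroxide on long exposure.

The fallback sets out from 17 and comes back at 18. Instead of relying on chemoselectivity, both reactions are driven to completion. Compound 17 is kept in methanol with p-TsOH and 3 Å molecular sieves until ketal exchange and esterification are complete, giving methyl 2-[(3R,6S)-3-[(6E)-hexadeca-6,15-dien-4-yn-1-yl]-3-methoxy-1,2-dioxan-6-yl]acetate F7. This neutral compound can be freed from any C3 epimer on silica. LiOH in THF/H2O at 0 °C then returns the acid 18.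

Further compounds
F1 | step 8 | ethyl (2E,12E)-6-oxodocosa-2,12,21-trien-10-ynoate | C=CCCCCCCC/C=C/C#CCCCC(=O)CC/C=C/C(=O)OCC
F2 | step 8 | ethyl (2E,12E)-6-hydroperoxy-6-methoxydocosa-2,12,21-trien-10-ynoate | C=CCCCCCCC/C=C/C#CCCCC(OC)(OO)CC/C=C/C(=O)OCC
F3 | step 8 | ethyl 2-[3-[(6E)-hexadeca-6,15-dien-4-yn-1-yl]-3-methoxy-1,2-dioxan-6-yl]acetate (mixture of stereoisomers at C3 and C6) | C=CCCCCCCC/C=C/C#CCCCC1(OC)CCC(CC(=O)OCC)OO1
F4 | step 8 | ethyl 2-[(3R,6S)-3-[(6E)-hexadeca-6,15-dien-4-yn-1-yl]-3-methoxy-1,2-dioxan-6-yl]acetate | C=CCCCCCCC/C=C/C#CCCC[C@]1(OC)CC[C@@H](CC(=O)OCC)OO1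
F5 | step 7 | (3R,12E)-3-hydroxy-1-[(4R)-4-(propan-2-yl)-2-sulfanylidene-1,3-thiazolidin-3-yl]docosa-12,21-dien-10-yne-1,6-dione | C=CCCCCCCC/C=C/C#CCCCC(=O)CC[C@@H](O)CC(=O)N1[C@H](C(C)C)CSC1=S
F6 | step 7 | (3R,12E)-3-hydroxy-6-oxodocosa-12,21-dien-10-ynoic acid | C=CCCCCCCC/C=C/C#CCCCC(=O)CC[C@@H](O)CC(=O)O
F7 | step 9 | methyl 2-[(3R,6S)-3-[(6E)-hexadeca-6,15-dien-4-yn-1-yl]-3-methoxy-1,2-dioxan-6-yl]acetate | C=CCCCCCCC/C=C/C#CCCC[C@]1(OC)CC[C@@H](CC(=O)OC)OO1
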